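**Numbering used.** Decalin atoms are numbered as in naphthalene (ring A = C4a, C5–C8, C8a; ring B = C1–C4, C4a, C8a). The ylidene arm is C1′–C3′ (C2′ = ketone, C3′ = CH2OH). The acid chain is C1″ (CO2H) to C7″ (the carbon bonded to C1).

## Structural features

Compound 37 is a cis-fused octalin in which ring A is a saturated cyclohexane and ring B carries the C3 methyl, the C3=C4 alkene and an exocyclic C2=C1′ ylidene ending in a hydroxyacetyl ketone, with the acyl group on the C1 side (E). C1 bears a (2E,4Z,6E)-4,6-dimethylhepta-2,4,6-trienoic acid. Six stereocentres are contiguous: the C6 methyl, C7 hydroxyl and C8 methyl are mutually trans and all equatorial on ring A, C8 adjoins the cis ring fusion (C8a, C4a), and C8a adjoins C1, whose chain is trans to the C8a–C8 bond. H1 is doubly allylic and γ to the dienone, so base can epimerise C1 or move the ylidene into the ring; the 4″Z trisubstituted alkene, the α-hydroxy ketone and the polyene acid are also sensitive. The α-branched aldehydes that must flank C8 and C1 on the way are epimerisable. The real difficulty is the C1/C2 region: an sp3 C1 carrying a geometrically defined triene must be set next to the ylidene without ever pairing a C1 carbonyl with a C2 carbonyl or exposing the dienone to base. The key step exploits ring A: the C7 carbinol beside the C6 methyl is what a C7 ketyl on the C8a arm leaves when it adds to the inner carbon (C6) of an allyl group on C4a, so that one C6–C7 bond gives ring A, the hydroxyl and the methyl together.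

## Logic of the disconnections

37 ⇒ 36 ⇒ 35. After the two silyl ethers are put back, the C6″–CH3 bond is cut. C6″ then carries a bromine, and the 6″E geometry follows from the order in which two groups are attached to a gem-dibromide carbon. The methyl goes on last because the palladium intermediate cis to C1 must not find an alkyne within reach. The forward step must be a non-basic, stereoretentive coupling that tolerates the acid, the dienone and H1.

35 ⇒ 34. No skeletal bond is cut; the C2=C1′ ylidene and the C2′ ketone are traced to a tertiary propargylic carbinol at C2 (Meyer–Schuster). This keeps C2 as a non-enolisable sp3 centre through all basic steps, so H1 becomes acidic only at the end. The forward step must transpose oxygen without ionising toward C1, and must give the E isomer.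

34 ⇒ 33 ⇒ 26 + 32. The C5″–C6″ sp2–sp2 bond is cut. This is convergent and brings the 4″Z and 2″E alkenes in ready-made in 32. The forward coupling must occur only at the C–Br bond trans to C1, with retention in both partners.

26 ⇒ 25 ⇒ 24 ⇒ 20 + 21, and 20 ⇒ 18. The C6″=C7″ bond (dibromo-olefination), the C2–C1′ bond (acetylide addition) and the C1–C7″ bond (aldol with formaldehyde) are cut in turn. C1 is the α′ carbon of the C2 ketone in 18, and the same ketone then accepts the alkyne. The forward steps need kinetic α′ enolisation, attack on C1 anti to the C8a–C8 bond, and conversion of C2 to a carbinol before C7″ is raised to an aldehyde.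

18 ⇒ 17 ⇒ 16. No skeletal bond is cut; the C2 ketone and C3=C4 alkene are traced to a C2=C3 enol silane (Saegusa–Ito). An ene-ketal would be the more obvious mask, but it has three drawbacks:
- it places a trisubstituted C3=C4 alkene 1,3 to the ketyl-bearing arm, opening a 5-exo path to a bicyclo[3.2.1]octane;
- it is acid-labile;
- it costs separate dehydrogenation, ketalisation and deketalisation steps.

The enol silane comes directly from the cycloaddition, and its reachable carbon is the oxygen-bearing one.

16 ⇒ 15. The C6–C7 bond is cut and ring A is opened. This removes two stereocentres and leaves a monocyclic compound with two cis arms. The forward step must be a 6-exo ketyl–olefin closure through a chair that puts O–Sm and both methyls equatorial.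

15 ⇒ 14 ⇒ 13 ⇒ 12 ⇒ 10 ⇒ 9. The C5–C6 bond is cut (vinyl Grignard on the lactol carbon C5) and the C5 oxygen is restored. The lactone differentiates C5 (acyl) from C7 (alkoxy) without protecting-group steps. The forward sequence must remove the C5 oxygen reductively with the alkene ending terminal.

9 ⇒ 6 + 8. The C1–C8a and C4–C4a bonds are cut (Diels–Alder). This sets the cis fusion and ties C8a to C8. The forward step needs para regiochemistry from the silyloxy group and approach anti to the ring methyl of 6.

6 ⇒ 4 ⇒ 3 ⇒ 2 ⇒ 1; 8 ⇒ 7; 32 ⇒ 31 ⇒ 29 ⇒ 27. The C4a=C8a alkene of 6 is cut by Z-selective olefination and the lactone C–O bond is opened, which leads to chiral-pool 1 with the ester carbon becoming C8a. 8 is the enol silane of 7. The C2″=C3″ bond of 32 is a Wittig bond, and the Z iodoalkene of 29 comes from anti-carbometalation of 27.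

## Other disconnections considered

Alternative 1: Cut C4–C4a and C1–C8a with ring A intact. Diene 8 would add to the ring A enone A2 to give the cis-fused adduct A1.
- In favour: an enone is a better dienophile than lactone 6, so on cycloaddition reactivity this plan is the better one.
- In favour: regiocontrol and facial control (silyloxy group, C8 methyl next to the β-carbon) are the same as in the chosen plan, and C6, C7 and C8 do not depend on a radical transition state.
- Against: A2 needs three contiguous stereocentres made by separate asymmetric chemistry, whereas 6 needs one centre from the chiral pool.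
- Against: the C5 ketone of A1 has no counterpart in 37 and must be removed in about three steps next to an enol silane.
- Against: while the C5 ketone is present, C4a is epimerisable toward the trans-fused decalone.
- Comparison: equal on ring B construction; the chosen plan is shorter on ring A because C6 and C7 arise in one step from an achiral arm.

Alternative 2: Cut C1–C8a. Base would close the β-keto ester A3 by 6-exo-trig Michael addition onto the ring A enone to give A4.
- In favour: the C1 carbon, the C2 oxygen and the C3=C4 alkene arrive in one step, which is better than the separate C1 hydroxymethylation of the chosen plan; no divalent samarium or HMPA is needed.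
- In favour: C8a and C8 settle under thermodynamic control.
- Against: the Z enone arm must be made and kept Z.
- Against: the C4a/C6 pair on A3 must be set separately.
- Against: the C7 ketone needs a stereoselective reduction beside a second carbonyl.
- Against: the C1 ester of A4 sits on a β-dicarbonyl, so turning it into the chain aldehyde requires reduction and protection of C2 and gives back the gain.
- Comparison: more ring B functionality per step, and a reversible polar mechanism against an irreversible radical one; overall step economy is about equal after the redox corrections.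

Alternative 3: Cut C1–C2. Lewis-acid activation of the ynone in A6 would let the silyl dienol ether attack through C1 (6-exo-dig) to give A5.
- In favour: one step forms ring B, the C1 stereocentre, the ylidene enone and an enal handle. For the C1/C2 region this is the better plan on step count after ring closure.
- Against: A6 is a cyclohexane with five contiguous stereocentres and two sensitive arms, so the length moves into its preparation.
- Against: the C1 configuration and ylidene geometry rest on kinetic allenolate protonation.
- Against: A5 exposes H1 between an enal and the dienone before the base-mediated Z-selective olefinations; the chosen plan keeps C2 as a carbinol until the triene is in place.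
- Comparison: equal on the need for late Z-alkene control; the chosen plan is safer on mechanism, Alternative 3 is more convergent on paper.

Key step: step 12

Remark on the chemistry: centres that are later removed or become trigonal (the anomeric carbon of 10, C5 of 11 and 12, C2 of 23–26, 33 and 34) are carried as mixtures and are left undefined in the SMILES.

## Route

Step 1
Reactants: 1 methyl (S)-3-hydroxy-2-methylpropanoate
Product: 2 methyl (S)-3-(tert-butyldimethylsilyloxy)-2-methylpropanoate
Conditions: TBSCl, imidazole, DMF, 0 °C to rt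
Reagents that add atoms: tert-butyldimethylsilyl chloride, CC(C)(C)[Si](C)(C)Cl
Why: Imidazole-promoted silylation of the primary alcohol; the α-stereocentre (future C8) is not touched.

Step 2
Reactants: 2 methyl (S)-3-(tert-butyldimethylsilyloxy)-2-methylpropanoate
Product: 3 (S)-3-(tert-butyldimethylsilyloxy)-2-methylpropanal
Conditions: i-Bu2AlH (1.05 equiv), CH2Cl2, −78 °C; aq. KNaC4H4O6; used crude
Reagents that add atoms: none
Why: Partial ester reduction stops at the aluminium hemiacetal at −78 °C and releases the aldehyde on work-up; the α-methyl aldehyde is used at once so that the future C8 centre does not epimerise.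

Step 3
Reactants: 3 (S)-3-(tert-butyldimethylsilyloxy)-2-methylpropanal
Product: 4 methyl (R,Z)-5-(tert-butyldimethylsilyloxy)-4-methylpent-2-enoate
Conditions: (CF3CH2O)2P(O)CH2CO2Me, KN(SiMe3)2, 18-crown-6, THF, −78 °C
Reagents that add atoms: methyl bis(2,2,2-trifluoroethyl)phosphonoacetate, COC(=O)CP(=O)(OCC(F)(F)F)OCC(F)(F)F
Why: Still–Gennari olefination: the electron-poor phosphonate eliminates fast from the kinetic adduct and gives the (Z)-enoate needed for lactonisation; cold, non-equilibrating conditions leave the α-centre intact.

Step 4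
Reactants: 4 methyl (R,Z)-5-(tert-butyldimethylsilyloxy)-4-methylpent-2-enoate
Product: 6 (R)-5-methyl-5,6-dihydro-2H-pyran-2-one, via hydroxy enoate 5 (not isolated)
Conditions: p-TsOH·H2O (cat.), MeOH, rt; then toluene, 60 °C
Reagents that add atoms: none
Why: Acid methanolysis removes the silyl ether and the cis-disposed hydroxyl closes onto the ester (six-membered lactonisation with loss of methanol); no stereocentre is affected.

Step 5
Reactants: 7 3-methylbut-3-en-2-one
Product: 8 2-(tert-butyldimethylsilyloxy)-3-methylbuta-1,3-diene
Conditions: TBSOTf, Et3N, Et2O, 0 °C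
Reagents that add atoms: tert-butyldimethylsilyl triflate, CC(C)(C)[Si](C)(C)OS(=O)(=O)C(F)(F)F
Why: Soft enolisation–silylation of an enone whose only α-hydrogens are on the methyl group gives a single 2-silyloxydiene.

Step 6
Reactants: 6 (R)-5-methyl-5,6-dihydro-2H-pyran-2-one; 8 2-(tert-butyldimethylsilyloxy)-3-methylbuta-1,3-diene
Product: 9 cis-fused lactone carrying the C2=C3 enol silane (C5 lactone carbonyl on C4a; C8 methyl cis to H8a)
Conditions: Me2AlCl (0.3 equiv), CH2Cl2, −40 to 0 °C
Reagents that add atoms: none
Why: Lewis-acid-catalysed Diels–Alder cycloaddition; the silyloxy group makes the adjacent diene terminus the nucleophilic one, which bonds to the β-carbon of 6 (future C8a), so the C2 oxygen ends para to C4a. Suprafacial addition gives the cis C4a/C8a fusion, and the diene approaches the face of 6 opposite its ring methyl, which sets C8a and C4a relative to C8.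

Step 7
Reactants: 9 cis-fused enol silane lactone
Product: 10 lactol of 9 (C5 hemiacetal)
Conditions: i-Bu2AlH (1.1 equiv), CH2Cl2, −78 °C
Reagents that add atoms: none
Why: Low-temperature hydride reduction of the lactone stops at the lactol; the enol silane is inert to hydride.

Step 8
Reactants: 10 lactol of 9
Product: 12 bis(methyl carbonate) of the C5 vinyl carbinol and the C7 alcohol, via magnesium dialkoxide 11 (not isolated)
Conditions: CH2=CHMgBr (2.5 equiv), THF, 0 °C to rt; then ClCO2Me, 0 °C
Reagents that add atoms: vinylmagnesium bromide, C=C[Mg]Br; methyl chloroformate, COC(=O)Cl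
Why: Grignard addition to the open hydroxy-aldehyde form of the lactol forms the C5–C6 bond, and both magnesium alkoxides are acylated in the same flask; the new C5 carbinol centre is uncontrolled and is removed in step 9.

Step 9
Reactants: 12 bis(methyl carbonate)
Product: 13 C4a-allyl compound with C7 methyl carbonate
Conditions: Pd(OAc)2 (5 mol%), n-Bu3P, HCO2H, Et3N, THF, 50 °C
Reagents that add atoms: none
Why: Palladium-catalysed formate hydrogenolysis of an allylic carbonate: zerovalent palladium ionises only the allylic carbonate to an η3-allyl complex, and hydride from formate is delivered to the more substituted terminus C5, which leaves the terminal C6=CH2 alkene. The primary carbonate and the enol silane do not react.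

Step 10
Reactants: 13 C4a-allyl compound with C7 methyl carbonate
Product: 14 C7 primary alcohol with the C4a allyl arm
Conditions: i-Bu2AlH (3.5 equiv), CH2Cl2, −78 to 0 °C
Reagents that add atoms: none
Why: Hydride cleavage of the carbonate frees the C7 alcohol without acid or alkoxide, so the enol silane and the terminal alkene survive.

Step 11
Reactants: 14 C7 primary alcohol with the C4a allyl arm
Product: 15 cis allyl/formylethyl cyclohexene with the C2=C3 enol silane (C7 aldehyde on the C8a arm)
Conditions: Dess–Martin periodinane, pyridine, CH2Cl2, 0 °C; used crude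
Reagents that add atoms: none
Why: Dess–Martin oxidation under pyridine buffering gives the α-branched aldehyde without touching the enol silane; 15 is used immediately to avoid epimerisation at C8.

Step 12
Reactants: 15 cis allyl/formylethyl cyclohexene enol silane
Product: 16 cis-decalin C7 carbinol with C6 and C8 methyls and the C2=C3 enol silane
Conditions: SmI2 (3 equiv), HMPA (12 equiv), t-BuOH (2 equiv), THF, 0 °C, slow addition of 15
Reagents that add atoms: none
Why: SmI2 activated by HMPA transfers one electron to the C7 aldehyde; the samarium ketyl (trivalent samarium on oxygen) adds to C6, the inner carbon of the allyl group, and the primary radical left on the outer carbon is reduced by a second SmI2 and protonated by t-BuOH to the C6 methyl. The closest known reaction type is the SmI2/HMPA-promoted reductive ketyl–olefin cyclisation of unactivated olefinic aldehydes and ketones. Ring A closes in the 6-exo-trig radical mode through the C6–C7 bond, the 7-endo mode being stereoelectronically disfavoured. C7 is set by a chair transition state in which the bulky O–Sm group and the existing C8 methyl are both equatorial, so the hydroxyl is trans to the C8 methyl; C6 is set by the alkene lying anti to the ketyl oxygen in that chair, which leaves the new methyl equatorial and trans to the hydroxyl; the cis fusion is inherited from the cis arms of 15. The step needs cyclisation to win over pinacol coupling and simple reduction, which the cis-1,2 disposition of the two arms and slow addition to excess reductant should secure. It also needs site selectivity between the two alkenes: the only other alkene is the tetrasubstituted, electron-rich enol silane, whose reachable carbon C2 bears the silyloxy group, so the nucleophilic ketyl has no productive 5-exo alternative. The enol silane itself is inert to divalent samarium.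

Step 13
Reactants: 16 cis-decalin C7 carbinol
Product: 17 C7 tert-butyldimethylsilyl ether of 16
Conditions: TBSOTf, 2,6-lutidine, CH2Cl2, −78 to 0 °C
Reagents that add atoms: tert-butyldimethylsilyl triflate, CC(C)(C)[Si](C)(C)OS(=O)(=O)C(F)(F)F
Why: Silyl triflate with a hindered pyridine base silylates the hindered equatorial C7 hydroxyl; the enol silane is stable to these non-protic conditions.

Step 14
Reactants: 17 C7 silyl ether with the C2=C3 enol silane
Product: 18 decalin enone (C2 ketone; C3=C4; C7 silyl ether)
Conditions: Pd(OAc)2 (1.1 equiv), MeCN, 40 °C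
Reagents that add atoms: none
Why: Saegusa–Ito oxidation: divalent palladium exchanges with the enol silane to a C3-bound palladium enolate, and syn β-hydride elimination toward C4 gives the conjugated enone; any exocyclic isomer from elimination into the methyl group should isomerise to the endocyclic enone.

Step 15
Reactants: 18 decalin enone
Product: 20 C1-hydroxymethyl enone (C1 substituent trans to the C8a–C8 bond), via lithium enolate 19 (not isolated)
Conditions: LiN(i-Pr)2, THF, −78 °C; CH2O (gas), −78 °C; aq. NH4Cl
Reagents that add atoms: formaldehyde, C=O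
Why: Kinetic deprotonation of the enone occurs at the α′ carbon C1 (cross-conjugated enolate), and aldol addition to monomeric formaldehyde forms the C1–C7″ bond. The electrophile enters axially on the face opposite the pseudoaxial C8a–C8 bond, which sets C1.

Step 16
Reactants: 20 C1-hydroxymethyl enone; 21 tert-butyldimethyl(prop-2-yn-1-yloxy)silane
Product: 24 bis(trimethylsilyl) ether of the C2 alkynyl carbinol (C1 CH2OSiMe3; C2 OSiMe3), via lithium acetylide 22 (not isolated), via dilithium dialkoxide 23 (not isolated)
Conditions: 21 (3.5 equiv), n-BuLi, THF, −78 °C; add 20; then Me3SiCl, −78 to 0 °C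
Reagents that add atoms: chlorotrimethylsilane, C[Si](C)(C)Cl
Why: Lithium acetylides add 1,2 to enones; one equivalent deprotonates the hydroxyl and another attacks the C2 carbonyl, and both alkoxides are capped in the same flask. The C2 configuration is irrelevant because C2 becomes trigonal in step 24.

Step 17
Reactants: 24 bis(trimethylsilyl) ether
Product: 25 C1 aldehyde with the C2 trimethylsilyloxy alkynyl carbinol
Conditions: (COCl)2, DMSO, CH2Cl2, −78 to −40 °C; Et3N
Reagents that add atoms: none
Why: Swern conditions cleave and oxidise primary trimethylsilyl ethers directly to aldehydes, whereas the tertiary silyl ether has no carbinol hydrogen and is retained; low temperature and brief amine contact limit epimerisation at C1.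

Step 18
Reactants: 25 C1 aldehyde
Product: 26 C1 (2,2-dibromovinyl) compound
Conditions: CBr4, PPh3, Et3N, CH2Cl2, 0 °C
Reagents that add atoms: carbon tetrabromide, BrC(Br)(Br)Br
Why: Ramirez dibromo-olefination (first stage of the Corey–Fuchs sequence); the small, reactive ylide Ph3P=CBr2 should convert even this hindered aldehyde, and no stereocentre or alkene geometry is created.

Step 19
Reactants: 27 prop-2-yn-1-ol
Product: 29 (Z)-3-iodo-2-methylprop-2-en-1-ol, via magnesacycle 28 (not isolated)
Conditions: MeMgBr (2.5 equiv), CuI (10 mol%), THF, −10 °C to rt; then I2, −40 to 0 °C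
Reagents that add atoms: methylmagnesium bromide, C[Mg]Br; iodine, [I][I]
Why: Copper-catalysed, alkoxide-directed anti-carbomagnesiation places the methyl on the internal alkyne carbon and magnesium on the terminal carbon cis to the CH2O group (five-membered chelate); iodinolysis with retention gives the (Z)-iodide.

Step 20
Reactants: 29 (Z)-3-iodo-2-methylprop-2-en-1-ol
Product: 31 methyl (2E,4Z)-5-iodo-4-methylpenta-2,4-dienoate, via iodoenal 30 (not isolated)
Conditions: MnO2, Ph3P=CHCO2Me, CH2Cl2, rt
Reagents that add atoms: methyl (triphenylphosphoranylidene)acetate, COC(=O)C=P(c1ccccc1)(c1ccccc1)c1ccccc1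
Why: Tandem oxidation–Wittig: MnO2 oxidises the allylic alcohol and the stabilised ylide traps the sensitive (Z)-iodoenal as it forms, giving the (E)-acrylate while the Z iodoalkene is kept.

Step 21
Reactants: 31 methyl (2E,4Z)-5-iodo-4-methylpenta-2,4-dienoate
Product: 32 methyl (2E,4Z)-4-methyl-5-(tributylstannyl)penta-2,4-dienoate
Conditions: (Bu3Sn)2, Pd(PPh3)4 (5 mol%), toluene, 80 °C
Reagents that add atoms: hexabutylditin, CCCC[Sn](CCCC)(CCCC)[Sn](CCCC)(CCCC)CCCC
Why: Palladium-catalysed stannylation (oxidative addition, transmetalation with the distannane, reductive elimination) replaces iodine by tin with retention of the Z geometry.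

Step 22
Reactants: 26 C1 (2,2-dibromovinyl) compound; 32 methyl (2E,4Z)-4-methyl-5-(tributylstannyl)penta-2,4-dienoate
Product: 33 methyl (2E,4Z,6Z)-6-bromo-4-methylhepta-2,4,6-trienoate bonded through C7″ to C1 (C2 trimethylsilyloxy alkynyl carbinol retained)
Conditions: Pd2(dba)3 (5 mol%), P(2-furyl)3, toluene, 70 °C
Reagents that add atoms: none
Why: Stille coupling of a 1,1-dibromoalkene is selective for the C–Br bond trans to the C1 substituent, the less hindered one, and both partners react with retention, which gives the 6″Z bromotriene with the 4″Z and 2″E alkenes unchanged. The palladium intermediate is trans to C1 and cannot reach the alkyne.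

Step 23
Reactants: 33 bromotrienoate with silylated carbinol
Product: 34 (2E,4Z,6Z)-6-bromo-trienoic acid with the free C2 alkynyl carbinol
Conditions: LiOH, THF/MeOH/H2O, rt; dilute HCl to pH 4, 0 °C
Reagents that add atoms: lithium hydroxide, [Li+].[OH-]
Why: Saponification of the methyl ester; the tertiary trimethylsilyl ether should be cleaved by the same aqueous methanolic hydroxide, whereas the tert-butyldimethylsilyl ethers and the vinyl bromide are stable. Careful acidification avoids ionising the tertiary carbinol.

Step 24
Reactants: 34 bromotrienoic acid with free C2 alkynyl carbinol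
Product: 35 6″-bromo analogue of 36 (C2=C1′ ylidene with silylated hydroxyacetyl ketone)
Conditions: Ph3PAuNTf2 (5 mol%), MeOH (2 equiv), toluene, rt
Reagents that add atoms: none
Why: Meyer–Schuster rearrangement under monovalent gold catalysis: a formal 1,3-shift of the tertiary hydroxyl to the alkyne terminus and tautomerisation of the allenol give the C2=C1′ enone. The E isomer (acyl group on the C1 side, away from the C3 methyl) is the thermodynamic one because the chain at C1 is axial and leaves only H1 in the ylidene plane.

Step 25
Reactants: 35 6″-bromo analogue of 36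
Product: 36 7,3′-bis-O-(tert-butyldimethylsilyl) derivative of 37
Conditions: Me2Zn (3 equiv), Pd(P(t-Bu)3)2 (5 mol%), THF, 0 °C to rt
Reagents that add atoms: dimethylzinc, C[Zn]C
Why: Negishi coupling of the (Z)-2-bromo-1,3-diene; the bulky, electron-rich phosphine gives fast transmetalation and reductive elimination with retention, which makes the C6″=C7″ bond E. The conditions are non-basic, so H1 and the dienone are not disturbed; one equivalent of Me2Zn is consumed by the acid.

Step 26
Reactants: 36 bis-silyl ether of the target
Product: 37 target acid CNP0219601.2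
Conditions: HF·pyridine, pyridine, THF, 0 °C to rt
Reagents that add atoms: none
Why: Fluoride cleavage of both silyl ethers under buffered, weakly acidic conditions that neither enolise toward C1 nor isomerise the triene.

## Compound list

1 | methyl (S)-3-hydroxy-2-methylpropanoate | COC(=O)[C@@H](C)CO | starting material
2 | methyl (S)-3-(tert-butyldimethylsilyloxy)-2-methylpropanoate | COC(=O)[C@@H](C)CO[Si](C)(C)C(C)(C)C | intermediate
3 | (S)-3-(tert-butyldimethylsilyloxy)-2-methylpropanal | O=C[C@@H](C)CO[Si](C)(C)C(C)(C)C | intermediate
4 | methyl (R,Z)-5-(tert-butyldimethylsilyloxy)-4-methylpent-2-enoate | COC(=O)/C=C\[C@@H](C)CO[Si](C)(C)C(C)(C)C | intermediate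
5 | methyl (R,Z)-5-hydroxy-4-methylpent-2-enoate (not isolated) | COC(=O)/C=C\[C@@H](C)CO | intermediate
6 | (R)-5-methyl-5,6-dihydro-2H-pyran-2-one | O=C1C=C[C@@H](C)CO1 | intermediate
7 | 3-methylbut-3-en-2-one | CC(=O)C(C)=C | starting material
8 | 2-(tert-butyldimethylsilyloxy)-3-methylbuta-1,3-diene | C=C(O[Si](C)(C)C(C)(C)C)C(C)=C | intermediate
9 | cis-fused Diels–Alder lactone (C5 carbonyl on C4a, O on C7, C8 methyl cis to H8a, C2=C3 silyl enol ether) | CC1=C(O[Si](C)(C)C(C)(C)C)C[C@@H]2[C@@H](C)COC(=O)[C@@H]2C1 | intermediate
10 | lactol of 9 (C5 hemiacetal, anomers) | CC1=C(O[Si](C)(C)C(C)(C)C)C[C@@H]2[C@@H](C)COC(O)[C@@H]2C1 | intermediate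
11 | bis(bromomagnesium) alkoxide of the C5 vinyl carbinol and C7 alcohol (not isolated) | CC1=C(O[Si](C)(C)C(C)(C)C)C[C@H]([C@@H](C)CO[Mg]Br)[C@H](C(O[Mg]Br)C=C)C1 | intermediate
12 | bis(methyl carbonate): C5 allylic carbonate (epimers) and C7 carbonate | CC1=C(O[Si](C)(C)C(C)(C)C)C[C@H]([C@@H](C)COC(=O)OC)[C@H](C(OC(=O)OC)C=C)C1 | intermediate
13 | C4a-allyl compound with C7 methyl carbonate | CC1=C(O[Si](C)(C)C(C)(C)C)C[C@H]([C@@H](C)COC(=O)OC)[C@H](CC=C)C1 | intermediate
14 | C7 primary alcohol with the C4a allyl arm | CC1=C(O[Si](C)(C)C(C)(C)C)C[C@H]([C@@H](C)CO)[C@H](CC=C)C1 | intermediate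
15 | key-step precursor: cis allyl (C4a) / (R)-1-formylethyl (C8a) cyclohexene, C2=C3 silyl enol ether | CC1=C(O[Si](C)(C)C(C)(C)C)C[C@H]([C@@H](C)C=O)[C@H](CC=C)C1 | intermediate
16 | key-step product: cis-decalin C7 carbinol, C6 and C8 methyls trans to it, C2=C3 silyl enol ether | CC1=C(O[Si](C)(C)C(C)(C)C)C[C@@H]2[C@@H](C)[C@H](O)[C@@H](C)C[C@@H]2C1 | intermediate
17 | C7 tert-butyldimethylsilyl ether of 16 | CC1=C(O[Si](C)(C)C(C)(C)C)C[C@@H]2[C@@H](C)[C@H](O[Si](C)(C)C(C)(C)C)[C@@H](C)C[C@@H]2C1 | intermediate
18 | decalin enone (C2 ketone, C3=C4, C7 silyl ether) | CC1=C[C@H]2C[C@H](C)[C@@H](O[Si](C)(C)C(C)(C)C)[C@H](C)[C@H]2CC1=O | intermediate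
19 | lithium α′-enolate of 18 (C1=C2–OLi) (not isolated) | [Li+].CC1=C[C@H]2C[C@H](C)[C@@H](O[Si](C)(C)C(C)(C)C)[C@H](C)[C@H]2C=C1[O-] | intermediate
20 | C1-hydroxymethyl enone (CH2OH trans to the C8a–C8 bond) | CC1=C[C@H]2C[C@H](C)[C@@H](O[Si](C)(C)C(C)(C)C)[C@H](C)[C@H]2[C@H](CO)C1=O | intermediate
21 | tert-butyldimethyl(prop-2-yn-1-yloxy)silane | C#CCO[Si](C)(C)C(C)(C)C | starting material
22 | lithium acetylide of 21 (not isolated) | [Li+].[C-]#CCO[Si](C)(C)C(C)(C)C | intermediate
23 | dilithium dialkoxide of the C2 alkynyl carbinol (not isolated) | [Li+].[Li+].CC1=C[C@H]2C[C@H](C)[C@@H](O[Si](C)(C)C(C)(C)C)[C@H](C)[C@H]2[C@H](C[O-])C1([O-])C#CCO[Si](C)(C)C(C)(C)C | intermediate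
24 | bis(trimethylsilyl) ether (C1 CH2OSiMe3, C2 OSiMe3, C2 3-silyloxypropynyl) | CC1=C[C@H]2C[C@H](C)[C@@H](O[Si](C)(C)C(C)(C)C)[C@H](C)[C@H]2[C@H](CO[Si](C)(C)C)C1(O[Si](C)(C)C)C#CCO[Si](C)(C)C(C)(C)C | intermediate
25 | C1 aldehyde with C2 trimethylsilyloxy alkynyl carbinol | CC1=C[C@H]2C[C@H](C)[C@@H](O[Si](C)(C)C(C)(C)C)[C@H](C)[C@H]2[C@H](C=O)C1(O[Si](C)(C)C)C#CCO[Si](C)(C)C(C)(C)C | intermediate
26 | C1 (2,2-dibromovinyl) compound | CC1=C[C@H]2C[C@H](C)[C@@H](O[Si](C)(C)C(C)(C)C)[C@H](C)[C@H]2[C@H](C=C(Br)Br)C1(O[Si](C)(C)C)C#CCO[Si](C)(C)C(C)(C)C | intermediate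
27 | prop-2-yn-1-ol | C#CCO | starting material
28 | 4-methyl-2,5-dihydro-1,2-oxamagnesole (alkenylmagnesium alkoxide, not isolated) | CC1=C[Mg]OC1 | intermediate
29 | (Z)-3-iodo-2-methylprop-2-en-1-ol | OC/C(C)=C\I | intermediate
30 | (Z)-3-iodo-2-methylprop-2-enal (not isolated) | O=C/C(C)=C\I | intermediate
31 | methyl (2E,4Z)-5-iodo-4-methylpenta-2,4-dienoate | COC(=O)/C=C/C(C)=C\I | intermediate
32 | methyl (2E,4Z)-4-methyl-5-(tributylstannyl)penta-2,4-dienoate | COC(=O)/C=C/C(C)=C\[Sn](CCCC)(CCCC)CCCC | intermediate
33 | methyl (2E,4Z,6Z)-6-bromo-4-methylhepta-2,4,6-trienoate on C1, C2 trimethylsilyloxy alkynyl carbinol | CC1=C[C@H]2C[C@H](C)[C@@H](O[Si](C)(C)C(C)(C)C)[C@H](C)[C@H]2[C@H](/C=C(Br)/C=C(C)\C=C\C(=O)OC)C1(O[Si](C)(C)C)C#CCO[Si](C)(C)C(C)(C)C | intermediate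
34 | (2E,4Z,6Z)-6-bromo-trienoic acid with free C2 alkynyl carbinol | CC1=C[C@H]2C[C@H](C)[C@@H](O[Si](C)(C)C(C)(C)C)[C@H](C)[C@H]2[C@H](/C=C(Br)/C=C(C)\C=C\C(=O)O)C1(O)C#CCO[Si](C)(C)C(C)(C)C | intermediate
35 | 6″-bromo analogue of 36 (E ylidene, silylated hydroxyacetyl ketone) | CC1=C[C@H]2C[C@H](C)[C@@H](O[Si](C)(C)C(C)(C)C)[C@H](C)[C@H]2[C@H](/C=C(Br)/C=C(C)\C=C\C(=O)O)/C1=C\C(=O)CO[Si](C)(C)C(C)(C)C | intermediate
36 | 7,3′-bis-O-(tert-butyldimethylsilyl) derivative of 37 | CC1=C[C@H]2C[C@H](C)[C@@H](O[Si](C)(C)C(C)(C)C)[C@H](C)[C@H]2[C@H](/C=C(C)/C=C(C)\C=C\C(=O)O)/C1=C\C(=O)CO[Si](C)(C)C(C)(C)C | intermediate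
37 | CNP0219601.2 | CC1=C[C@H]2C[C@H](C)[C@@H](O)[C@H](C)[C@H]2[C@H](/C=C(C)/C=C(C)\C=C\C(=O)O)/C1=C\C(=O)CO | target

## Step count and least certain steps

Total: 26 steps. Longest linear sequence: 22 steps (steps 1–4, 6–18, 22–26). Step 5 and steps 19–21 are side branches.

**Step 12 (key step).** The 6-exo addition of an aldehyde ketyl to an unactivated alkene is slow, so pinacol dimerisation or simple reduction of the aldehyde may compete. A boat-like transition state would erode the C6/C7 selectivity, and C8 may epimerise in 15 before cyclisation.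
Fallback, from 14 back to 16: cross-metathesis of 14 with phenyl vinyl sulfone (second-generation Grubbs catalyst, CH2Cl2, 40 °C) would give the (E)-vinyl sulfone alcohol F1. Dess–Martin oxidation would give the sulfone aldehyde F2. SmI2 in THF/MeOH at −78 °C, without HMPA, would add the ketyl to the activated alkene and give the sulfonylmethyl carbinol F3. Reductive desulfonylation with SmI2/HMPA at rt would turn CH2SO2Ph into the C6 methyl and return to 16.

**Step 6.** The unactivated lactone may be too poor a dienophile, and the Lewis acid may divert the diene into silyl transfer and an open Mukaiyama–Michael adduct that does not ring-close; facial selectivity could also fall.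

**Step 15.** The aldol may dehydrate to the α-methylene ketone or add formaldehyde twice, facial selectivity at C1 may be incomplete, and the aldolate may undergo retro-aldol cleavage in step 16.
Fallback, from 18 (through 19) back to 20: trapping 19 with Me3SiCl would give the silyl dienol ether F4. Lewis-acid hydroxymethylation with aqueous formaldehyde and Yb(OTf)3 in THF/H2O (Mukaiyama aldol) would return to 20 under non-basic conditions.

**Step 22 (with step 25).** Coupling may occur twice or at the wrong C–Br bond, and the later methylation in step 25 may proceed with partial stereoinversion.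
Fallback, from 25 back to 36, avoiding 33–35 and step 25:
- Wittig reaction of 25 with 2-(triphenylphosphoranylidene)propanal would give the (E)-2-methylenal F5.
- Still–Gennari olefination with methyl 2-[bis(2,2,2-trifluoroethoxy)phosphoryl]propanoate would give the (2Z,4E)-dienoate F6.
- i-Bu2AlH would give the dienol F7.
- MnO2 with Ph3P=CHCO2Me would pass through the dienal F8 to the methyl (2E,4Z,6E)-trienoate F9.
- LiOH would give the hydroxy acid F10, and the gold-catalysed Meyer–Schuster rearrangement of step 24 would then give 36.

**Step 24.** The tertiary allylic–propargylic carbinol may ionise and eliminate toward C1 instead of transposing, or the ylidene may form without full E selectivity, in a substrate that already carries the bromotriene acid.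
Fallback, from 26 back to 35: K2CO3/MeOH would free the tertiary carbinol F11, and rearrangement at this simpler stage with an oxovanadium catalyst, VO(OSiPh3)3 in toluene at 80 °C, would give the ylidene dibromide F12. Saponification of 32 would give the stannyl dienoic acid F13. Stille coupling of F12 with F13 under the conditions of step 22 would return to 35.

## Further compounds

F1 | step 12 | (E)-vinyl sulfone alcohol from cross-metathesis of 14 | CC1=C(O[Si](C)(C)C(C)(C)C)C[C@H]([C@@H](C)CO)[C@H](C/C=C/S(=O)(=O)c2ccccc2)C1
F2 | step 12 | sulfone aldehyde | CC1=C(O[Si](C)(C)C(C)(C)C)C[C@H]([C@@H](C)C=O)[C@H](C/C=C/S(=O)(=O)c2ccccc2)C1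
F3 | step 12 | C6 (phenylsulfonyl)methyl analogue of 16 | CC1=C(O[Si](C)(C)C(C)(C)C)C[C@@H]2[C@@H](C)[C@H](O)[C@@H](CS(=O)(=O)c3ccccc3)C[C@@H]2C1
F4 | step 15 | trimethylsilyl dienol ether of 18 (C1=C2–OSiMe3) | CC1=C[C@H]2C[C@H](C)[C@@H](O[Si](C)(C)C(C)(C)C)[C@H](C)[C@H]2C=C1O[Si](C)(C)C
F5 | step 22 | (E)-2-methylenal on C1 | CC1=C[C@H]2C[C@H](C)[C@@H](O[Si](C)(C)C(C)(C)C)[C@H](C)[C@H]2[C@H](/C=C(C)/C=O)C1(O[Si](C)(C)C)C#CCO[Si](C)(C)C(C)(C)C
F6 | step 22 | methyl (2Z,4E)-2,4-dimethylpenta-2,4-dienoate on C1 | CC1=C[C@H]2C[C@H](C)[C@@H](O[Si](C)(C)C(C)(C)C)[C@H](C)[C@H]2[C@H](/C=C(C)/C=C(C)\C(=O)OC)C1(O[Si](C)(C)C)C#CCO[Si](C)(C)C(C)(C)C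
F7 | step 22 | (2Z,4E)-dienol | CC1=C[C@H]2C[C@H](C)[C@@H](O[Si](C)(C)C(C)(C)C)[C@H](C)[C@H]2[C@H](/C=C(C)/C=C(C)\CO)C1(O[Si](C)(C)C)C#CCO[Si](C)(C)C(C)(C)C
F8 | step 22 | (2Z,4E)-dienal (not isolated) | CC1=C[C@H]2C[C@H](C)[C@@H](O[Si](C)(C)C(C)(C)C)[C@H](C)[C@H]2[C@H](/C=C(C)/C=C(C)\C=O)C1(O[Si](C)(C)C)C#CCO[Si](C)(C)C(C)(C)C
F9 | step 22 | methyl (2E,4Z,6E)-trienoate with C2 trimethylsilyloxy alkynyl carbinol | CC1=C[C@H]2C[C@H](C)[C@@H](O[Si](C)(C)C(C)(C)C)[C@H](C)[C@H]2[C@H](/C=C(C)/C=C(C)\C=C\C(=O)OC)C1(O[Si](C)(C)C)C#CCO[Si](C)(C)C(C)(C)C
F10 | step 22 | (2E,4Z,6E)-trienoic acid with free C2 alkynyl carbinol | CC1=C[C@H]2C[C@H](C)[C@@H](O[Si](C)(C)C(C)(C)C)[C@H](C)[C@H]2[C@H](/C=C(C)/C=C(C)\C=C\C(=O)O)C1(O)C#CCO[Si](C)(C)C(C)(C)C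
F11 | step 24 | dibromovinyl compound with free C2 alkynyl carbinol | CC1=C[C@H]2C[C@H](C)[C@@H](O[Si](C)(C)C(C)(C)C)[C@H](C)[C@H]2[C@H](C=C(Br)Br)C1(O)C#CCO[Si](C)(C)C(C)(C)C
F12 | step 24 | ylidene enone carrying the C1 dibromovinyl group | CC1=C[C@H]2C[C@H](C)[C@@H](O[Si](C)(C)C(C)(C)C)[C@H](C)[C@H]2[C@H](C=C(Br)Br)/C1=C\C(=O)CO[Si](C)(C)C(C)(C)C
F13 | step 24 | (2E,4Z)-4-methyl-5-(tributylstannyl)penta-2,4-dienoic acid | OC(=O)/C=C/C(C)=C\[Sn](CCCC)(CCCC)CCCC
A1 | alternative 1 | cis-fused adduct with C2 silyl enol ether and C5 ketone | CC1=C(O[Si](C)(C)C(C)(C)C)C[C@@H]2[C@@H](C)[C@H](O[Si](C)(C)C(C)(C)C)[C@@H](C)C(=O)[C@@H]2C1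
A2 | alternative 1 | 5-(tert-butyldimethylsilyloxy)-4,6-dimethylcyclohex-2-en-1-one (ring A enone) | O=C1C=C[C@@H](C)[C@H](O[Si](C)(C)C(C)(C)C)[C@H]1C
A3 | alternative 2 | ring A enone with the (Z)-keto ester arm on C4a | O=C1C(C)=C[C@@H](/C=C(C)\C(=O)CC(=O)OC)C[C@@H]1C
A4 | alternative 2 | cis-fused ring B β-keto ester (enol form) with C7 ketone | CC1=C[C@H]2C[C@H](C)C(=O)[C@H](C)[C@H]2C(C(=O)OC)=C1O
A5 | alternative 3 | decalin with C1 enal arm and silylated hydroxyacetylidene | CC1=C[C@H]2C[C@H](C)[C@@H](O[Si](C)(C)C(C)(C)C)[C@H](C)[C@H]2[C@H](/C=C(C)/C=O)/C1=C\C(=O)CO[Si](C)(C)C(C)(C)C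
A6 | alternative 3 | ring A cyclohexane with (Z)-enynone arm on C4a and silyl dienol ether arm on C8a | C[C@H]1C[C@H](/C=C(C)\C#CC(=O)CO[Si](C)(C)C(C)(C)C)[C@H](/C=C/C(C)=C/O[Si](C)(C)C(C)(C)C)[C@@H](C)[C@@H]1O[Si](C)(C)C(C)(C)C
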